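- We begin by turning the last reading of each earlier run, product in percent of the charge, into concentration: 1.89 mM on Thursday's run, 2.08 mM on Friday's and 1.98 mM on Tuesday's.

| setting | Thursday's | Friday's | Tuesday's | flask |
|---|---|---|---|---|
| starting material | 10 mM | 15 mM | 20 mM | 20 mM |
| solid reagent | 22 mM | 22 mM | 22 mM | 22.0 mM |
| protic impurity | 1 mM | 1 mM | 2 mM | 1.00 mM |
| free catalyst | 1.7 mM | 1.7 mM | 1.7 mM | 1.7 mM |
| second catalyst | 0.22 mM | 0.22 mM | 0.22 mM | 0.22 mM |
| remark | run made earlier | run made earlier | run made earlier |  |
| time |  |  |  | 40 h |

- Thursday's (time / h: product / %): 4.00: 0; 10.0: 2.5; 20.0: 4.9; 30.0: 13.0; 40.0: 18.9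
- Friday's (time / h: product / %): 8.00: 1.0; 15.0: 1.5; 25.0: 6.4; 30.0: 11.2; 40.0: 13.9
- Tuesday's (time / h: product / %): 3.00: 0.9; 6.00: 0.6; 12.0: 1.0; 20.0: 4.3; 40.0: 9.9

(standard deviation of a reading: 1 percentage point)

- given per volume of solution although it is solid: solid reagent
- what was read earlier has a scatter of 1 percentage point, one standard deviation
- at the start none of the solid reagent is in solution

- gamma: doubling the solubility of the solid reagent, all else as stated
- beta: doubling the amount of free catalyst, all else as stated
- delta: doubling the dissolution coefficient of the solid reagent, all else as stated

- amount of product at 40 h, in percent of the starting material charged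
- the change that raises the amount of product at 40 h, in percent of the starting material charged most ("none" if none brings more than 2 percentage points) (gamma / beta / delta / none)
- amount of product at 40 h, in percent of the starting material charged, after beta

- Starting material: by hand, a rate proportional to [starting material] would lift product 1.50-fold from Thursday's run to Friday's, but it rises 1.10-fold, less than that, with readings scattering by 1 percentage point.
- Protic impurity: by hand, it should eat into product, yet Tuesday's run, with 2 mM against Friday's 1 mM, shows no loss in mM beyond that scatter; but the two runs also differ in starting material, 20 mM against 15 mM, so this comparison does not separate the two settings.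
- Second catalyst: the runs held it at the same 0.22 mM, so its effect is untested, but we commit to a count. The mean of those last readings in mM, divided by that charge, gives 9.02 for the turnover count, the mM of product at 40 h per mM of second catalyst charged. For the flask, that means 9.93%.
- Free catalyst: the runs did not turn it. If it acts on starting material, to which product answered weakly, we keep 9.93% after beta.
- Solid reagent: it starts undissolved, and Thursday's product grows 3.86-fold from 20.0 h to 40.0 h, faster than time. This points to dissolved reagent building up, so we choose gamma.
- The forecast, above ours, gives 10.5% (9% to 12.5%), picks gamma and puts beta at 15% (10.5% to 21%), saying “Doubling free catalyst may help only partly”.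
- The flask gives 9.47%; gamma adds 9.4 points, and beta gives 9.57%.

    solid reagent ⇌ partner, rate k1*(cs1 - [partner]) while solid is left; crystals form when [partner] > cs1 (solubility = 8.30 mM, k = 0.0823 h⁻¹)
    starting material + free catalyst ⇌ free catalyst + open intermediate (K = 1.10, k = 28.4 M⁻¹ h⁻¹)
    second catalyst + open intermediate ⇌ catalyst intermediate (K = 2270 M⁻¹, k = 22700 M⁻¹ h⁻¹)
    starting material + protic impurity → quenched substrate (k = 55.0 M⁻¹ h⁻¹)
    partner + catalyst intermediate → second catalyst + product (k = 41.7 M⁻¹ h⁻¹)

- At 40.0 h, catalyst intermediate, the resting state, holds 94.8% of the second catalyst in the flask, whose turnover count comes to 8.61. A neighbouring flask charged with 0.55 mM of second catalyst reaches 21.4% at 40.0 h, a turnover count of 7.79.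

The runs were computed with constants of no real substance; the scatter is artificial.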